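**Plan** (core atoms: C1 carries N, C2 is CH2, C3 the hydroxylated bridgehead, C4 the ketone, C5 the CH bridgehead, C6 the ring B carbinol, C7–C8 the epoxide with C8 on C3, C9 the carbinol next to C1)
Retrosynthesis: the amide N–acyl bond and the epoxide oxygen are removed first, then the ketol bond C3–C4. That bond is the bridge link shared by ring A (C1, C2, C3, C4, C5, C9) and ring B (C3 to C8); without it the core is a cis-cyclooctenone (C3-C2-C1-C9-C5-C6-C7-C8) whose formyl carbon C4 on C5 lies 1,5 across the ring from the C3 ketone.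
The eight-membered ring is cut at C7=C8 (metathesis) and the chain at C3–C8, C5–C6 and C9–C5, back to protected L-aspartic acid, a malonate, acrolein and a vinyl Grignard reagent.
Forward: chain assembly (Claisen, reduction, aldol, vinyl addition), ring-closing metathesis to the cyclooctene, oxidation, one carbene-catalysed transannular benzoin closing rings A and B together, then deprotection, N-acylation and epoxidation.
Stereochemistry: C1 from L-aspartic acid; C9 by substrate-controlled ketone reduction; C5 and C6 by an oxazolidinone-controlled syn aldol; C3 by the bridge geometry; C7 and C8 by hydroxyl-directed epoxidation.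

Key step: step 13

Remarks: the commercial N-Boc 4-tert-butyl ester of L-aspartic acid (1) is taken as the aspartic acid building block. The C3 carbinol made in step 10 is carried as both epimers (descriptor left open in 20 and 21), because step 12 oxidises it to the ketone.

**Route**

Step 1
Reactants: 1 (2S)-4-tert-butoxy-2-[(tert-butoxycarbonyl)amino]-4-oxobutanoic acid; 2 monobenzyl malonate
Product: 5 6-benzyl 1-tert-butyl (3S)-3-[(tert-butoxycarbonyl)amino]-4-oxohexanedioate, via acyl imidazolide 3 (not isolated), via acylmalonic half ester 4 (not isolated)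
Conditions: CDI, THF, 23 °C; then 2, MgCl2, Et3N, THF, 23 °C; 1 M citric acid
Reagents that add atoms: none
Why: Decarboxylative Claisen condensation: the acyl imidazolide 3 acylates the magnesium enolate of the malonate half ester under nearly neutral conditions and the acylmalonic acid 4 loses CO2 on acidification, which forms C9–C5 without touching the C1 stereocentre, the Boc group or the tert-butyl ester.

Step 2
Reactants: 5 6-benzyl 1-tert-butyl (3S)-3-[(tert-butoxycarbonyl)amino]-4-oxohexanedioate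
Product: 6 6-benzyl 1-tert-butyl (3S,4R)-3-[(tert-butoxycarbonyl)amino]-4-hydroxyhexanedioate
Conditions: NaBH4, THF/MeOH (4:1), −40 °C
Reagents that add atoms: none
Why: Substrate-controlled borohydride reduction of an N-carbamoyl α-amino ketone (1,2-induction, Cram-chelate model): with the carbonyl held syn to the NH-carbamate the hydride should enter past the C1 hydrogen and give the 1,2-anti amino alcohol (C9 R), the usual outcome for N-Boc γ-amino β-keto esters; the minor epimer is to be removed by chromatography.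

Step 3
Reactants: 6 6-benzyl 1-tert-butyl (3S,4R)-3-[(tert-butoxycarbonyl)amino]-4-hydroxyhexanedioate
Product: 7 6-benzyl 1-tert-butyl (3S,4R)-3-[(tert-butoxycarbonyl)amino]-4-[(tert-butyldimethylsilyl)oxy]hexanedioate
Conditions: TBSCl, imidazole, DMF, 23 °C
Reagents that add atoms: tert-butyldimethylsilyl chloride, CC(C)(C)[Si](C)(C)Cl
Why: Standard silylation of a secondary alcohol with the silyl chloride and imidazole, mild enough for the Boc group and both esters; it also blocks lactonisation onto the C3 ester.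

Step 4
Reactants: 7 6-benzyl 1-tert-butyl (3S,4R)-3-[(tert-butoxycarbonyl)amino]-4-[(tert-butyldimethylsilyl)oxy]hexanedioate
Product: 8 (3R,4S)-4-[(tert-butoxycarbonyl)amino]-6-tert-butoxy-3-[(tert-butyldimethylsilyl)oxy]-6-oxohexanoic acid
Conditions: H2 (1 atm), Pd/C, EtOAc, 23 °C
Reagents that add atoms: none
Why: Hydrogenolysis of the benzyl ester over palladium on carbon is selective at this stage because no alkene is present yet and the Boc group, tert-butyl ester and silyl ether are inert to it.

Step 5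
Reactants: 8 (3R,4S)-4-[(tert-butoxycarbonyl)amino]-6-tert-butoxy-3-[(tert-butyldimethylsilyl)oxy]-6-oxohexanoic acid; 9 (4S)-4-benzyl-1,3-oxazolidin-2-one
Product: 11 (4S)-4-benzyl-3-[(3R,4S)-4-[(tert-butoxycarbonyl)amino]-6-tert-butoxy-3-[(tert-butyldimethylsilyl)oxy]-6-oxohexanoyl]-1,3-oxazolidin-2-one, via mixed pivalic anhydride 10 (not isolated)
Conditions: t-BuCOCl, Et3N, THF, −20 °C; then 9, LiCl, −20 → 23 °C
Reagents that add atoms: none
Why: N-Acylation of the oxazolidinone through the mixed pivalic anhydride with LiCl activation is the standard way to load an acid onto this auxiliary and needs no strong base that could eliminate the β-silyloxy group.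

Step 6
Reactants: 11 (4S)-4-benzyl-3-[(3R,4S)-4-[(tert-butoxycarbonyl)amino]-6-tert-butoxy-3-[(tert-butyldimethylsilyl)oxy]-6-oxohexanoyl]-1,3-oxazolidin-2-one; 12 acrolein
Product: 15 (4S)-4-benzyl-3-[(2R,3R,4S)-4-[(tert-butoxycarbonyl)amino]-6-tert-butoxy-3-[(tert-butyldimethylsilyl)oxy]-2-[(1R)-1-hydroxyprop-2-en-1-yl]-6-oxohexanoyl]-1,3-oxazolidin-2-one, via Z-dibutylboron enolate 13 (not isolated), via dibutylboron aldolate 14 (not isolated)
Conditions: n-Bu2BOTf (2.2 equiv), i-Pr2NEt, CH2Cl2, −78 → 0 °C; then 12, −78 → 0 °C; pH 7 buffer, MeOH, 30% H2O2, 0 °C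
Reagents that add atoms: none
Why: Evans syn aldol reaction: the Z-dibutylboron enolate 13 adds to acrolein through a closed Zimmerman–Traxler chair in which the (S)-benzyl oxazolidinone shields one enolate face, so the syn aldol with C5 (R) and C6 (R) should form, C6–O syn-1,3 to C9–O and C4 anti to both; the auxiliary is expected to override the influence of the C9 centre, and excess boron triflate allows for binding to the carbamate.

Step 7
Reactants: 15 (4S)-4-benzyl-3-[(2R,3R,4S)-4-[(tert-butoxycarbonyl)amino]-6-tert-butoxy-3-[(tert-butyldimethylsilyl)oxy]-2-[(1R)-1-hydroxyprop-2-en-1-yl]-6-oxohexanoyl]-1,3-oxazolidin-2-one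
Product: 16 (4S)-4-benzyl-3-[(2R,3R,4S)-4-[(tert-butoxycarbonyl)amino]-6-tert-butoxy-3-[(tert-butyldimethylsilyl)oxy]-2-[(1R)-1-[(tert-butyldimethylsilyl)oxy]prop-2-en-1-yl]-6-oxohexanoyl]-1,3-oxazolidin-2-one
Conditions: TBSOTf, 2,6-lutidine, CH2Cl2, −78 → −20 °C
Reagents that add atoms: tert-butyldimethylsilyl trifluoromethanesulfonate, CC(C)(C)[Si](C)(C)OS(=O)(=O)C(F)(F)F
Why: Silylation of the hindered aldol hydroxyl with the silyl triflate and 2,6-lutidine at low temperature is routine for such adducts and prevents retro-aldol cleavage; a short reaction time at or below −20 °C spares the Boc group.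

Step 8
Reactants: 16 (4S)-4-benzyl-3-[(2R,3R,4S)-4-[(tert-butoxycarbonyl)amino]-6-tert-butoxy-3-[(tert-butyldimethylsilyl)oxy]-2-[(1R)-1-[(tert-butyldimethylsilyl)oxy]prop-2-en-1-yl]-6-oxohexanoyl]-1,3-oxazolidin-2-one
Product: 17 tert-butyl (3S,4R,5R,6R)-3-[(tert-butoxycarbonyl)amino]-4,6-bis[(tert-butyldimethylsilyl)oxy]-5-(hydroxymethyl)oct-7-enoate
Conditions: LiBH4, H2O (1 equiv), Et2O, 0 °C
Reagents that add atoms: none
Why: Reductive cleavage of the N-acyl oxazolidinone with LiBH4 and one equivalent of water turns the imide carbonyl C4 into the primary alcohol and releases the auxiliary, while the tert-butyl ester and silyl ethers are not reduced at 0 °C.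

Step 9
Reactants: 17 tert-butyl (3S,4R,5R,6R)-3-[(tert-butoxycarbonyl)amino]-4,6-bis[(tert-butyldimethylsilyl)oxy]-5-(hydroxymethyl)oct-7-enoate
Product: 18 tert-butyl N-[(3S,4R,5R,6R)-4,6-bis[(tert-butyldimethylsilyl)oxy]-5-(hydroxymethyl)-1-oxooct-7-en-3-yl]carbamate
Conditions: i-Bu2AlH (3.5 equiv), CH2Cl2, −78 °C; MeOH, then aq. potassium sodium tartrate
Reagents that add atoms: none
Why: Partial reduction of the ester with diisobutylaluminium hydride at −78 °C should stop at the aldehyde oxidation level; extra hydride is allowed for the OH and NH protons.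

Step 10
Reactants: 18 tert-butyl N-[(3S,4R,5R,6R)-4,6-bis[(tert-butyldimethylsilyl)oxy]-5-(hydroxymethyl)-1-oxooct-7-en-3-yl]carbamate; 19 vinylmagnesium bromide
Product: 20 tert-butyl N-[(5S,6R,7R,8R)-6,8-bis[(tert-butyldimethylsilyl)oxy]-3-hydroxy-7-(hydroxymethyl)deca-1,9-dien-5-yl]carbamate (both C3 epimers)
Conditions: 19 (5 equiv), THF, −78 → 0 °C; aq. NH4Cl
Reagents that add atoms: none
Why: Grignard 1,2-addition of the vinyl reagent to the aldehyde installs C8 and the second terminal alkene; both C3 epimers are acceptable because C3 becomes a ketone in step 12.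

Step 11
Reactants: 20 tert-butyl N-[(5S,6R,7R,8R)-6,8-bis[(tert-butyldimethylsilyl)oxy]-3-hydroxy-7-(hydroxymethyl)deca-1,9-dien-5-yl]carbamate
Product: 21 tert-butyl N-[(1S,2R,3R,4R,5Z)-2,4-bis[(tert-butyldimethylsilyl)oxy]-7-hydroxy-3-(hydroxymethyl)cyclooct-5-en-1-yl]carbamate (both C7 epimers, C7 of this name being core atom C3)
Conditions: RuCl2(=CHPh)(PCy3)(H2IMes) (second-generation Grubbs catalyst, 10 mol %), 1,4-benzoquinone (10 mol %), CH2Cl2 (2 mM), 40 °C
Reagents that add atoms: none
Why: Ring-closing metathesis of a 1,9-diene with two monosubstituted, allylically oxygenated alkenes, a known way to polyoxygenated cyclooctenes; the eight-membered ring can hold the new C7=C8 bond only as Z, high dilution favours closure over oligomerisation, the free allylic hydroxyl speeds initiation and benzoquinone suppresses alkene isomerisation.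

Step 12
Reactants: 21 tert-butyl N-[(1S,2R,3R,4R,5Z)-2,4-bis[(tert-butyldimethylsilyl)oxy]-7-hydroxy-3-(hydroxymethyl)cyclooct-5-en-1-yl]carbamate
Product: 22 tert-butyl N-[(1S,2R,3R,4R,5Z)-2,4-bis[(tert-butyldimethylsilyl)oxy]-3-formyl-7-oxocyclooct-5-en-1-yl]carbamate
Conditions: Dess–Martin periodinane (3 equiv), CH2Cl2, 0 → 23 °C
Reagents that add atoms: none
Why: Dess–Martin oxidation converts the allylic C3 alcohol (both epimers) into the enone and the primary C4 alcohol into the aldehyde in one operation under non-basic conditions, which should leave the epimerisable, β-silyloxylated C5 centre intact.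

Step 13
Reactants: 22 tert-butyl N-[(1S,2R,3R,4R,5Z)-2,4-bis[(tert-butyldimethylsilyl)oxy]-3-formyl-7-oxocyclooct-5-en-1-yl]carbamate
Product: 24 tert-butyl N-[(1R,2R,3S,5S,8R)-2,8-bis[(tert-butyldimethylsilyl)oxy]-5-hydroxy-9-oxobicyclo[3.3.1]non-6-en-3-yl]carbamate, via Breslow intermediate 23 (not isolated)
Conditions: 2-(pentafluorophenyl)-6,7-dihydro-5H-pyrrolo[2,1-c][1,2,4]triazol-2-ium tetrafluoroborate (20 mol %), i-Pr2NEt (20 mol %), toluene, 23 → 40 °C
Reagents that add atoms: none
Why: Proposed new method: the triazolylidene freed by the amine adds to the formyl carbon C4, proton transfer gives the Breslow intermediate 23, and its nucleophilic C4 attacks the C3 ketone that the cyclooctenone holds 1,5 across the ring, after which proton transfer and loss of the carbene give the ketol; the closest known reaction type is the carbene-catalysed intramolecular crossed benzoin of an aldehyde with a ketone to cyclic tertiary α-ketols, which has not been run transannularly in an eight-membered ring. The single new bond C3–C4 closes ring A (C1, C2, C3, C4, C5, C9) and ring B (C3 to C8) at once, each as a 6-exo-trig addition to the ketone carbonyl. The only new stereocentre, C3, is set by the one-carbon bridge: C4 can reach C3 only from the ring face on which C5 carries it, so the new hydroxyl must point outward. The step needs 1,2-addition to the ketone in preference to conjugate (Stetter) addition, to aldol closure from the C2 enolate and to epimerisation or β-elimination at C5; attack at C7 would close a four-membered ring, and the electron-poor N-pentafluorophenyl triazolium is deprotonated by a weak amine that should not enolise the substrate at a competitive rate. The cis relation of the formyl group to both silyloxy groups (set in steps 2 and 6) places these groups on the exo faces of the product, and the bridgehead ketol can neither enolise towards C5 nor dehydrate, which should make the closure a thermodynamic sink.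

Step 14
Reactants: 24 tert-butyl N-[(1R,2R,3S,5S,8R)-2,8-bis[(tert-butyldimethylsilyl)oxy]-5-hydroxy-9-oxobicyclo[3.3.1]non-6-en-3-yl]carbamate
Product: 25 (1S,4R,5R,6R,7S)-7-amino-1,4,6-trihydroxybicyclo[3.3.1]non-2-en-9-one hydrochloride
Conditions: HCl (4 M in 1,4-dioxane), H2O (10 equiv), 0 → 23 °C
Reagents that add atoms: hydrogen chloride, Cl
Why: Acidolysis removes the Boc group (loss of isobutene and CO2) and hydrolyses both secondary silyl ethers in one operation; the bridgehead ketol cannot enolise towards C5 or ionise easily at C3, so the core should survive, and the amine is kept as its hydrochloride.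

Step 15
Reactants: 26 hex-5-enenitrile; 27 pentylmagnesium bromide
Product: 29 undec-1-en-6-one, via ketimine magnesium salt 28 (not isolated)
Conditions: Et2O, 0 → 35 °C; then 2 M HCl, 23 °C
Reagents that add atoms: water, O
Why: Grignard addition to a nitrile stops at the ketimine salt 28, which gives the ketone on acidic hydrolysis; the isolated terminal alkene is inert.

Step 16
Reactants: 29 undec-1-en-6-one; 30 acrylic acid
Product: 31 (2E)-7-oxododec-2-enoic acid
Conditions: RuCl2(=CH-C6H4-2-O-i-Pr)(H2IMes) (second-generation Hoveyda–Grubbs catalyst, 5 mol %), 30 (3 equiv), CH2Cl2, 40 °C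
Reagents that add atoms: none
Why: Olefin cross-metathesis of a terminal alkene with acrylic acid is selective for the cross product and for the E isomer, since the electron-poor partner does not homodimerise readily.

Step 17
Reactants: 25 (1S,4R,5R,6R,7S)-7-amino-1,4,6-trihydroxybicyclo[3.3.1]non-2-en-9-one hydrochloride; 31 (2E)-7-oxododec-2-enoic acid
Product: 33 (2E)-7-oxo-N-[(1R,2R,3S,5S,8R)-2,5,8-trihydroxy-9-oxobicyclo[3.3.1]non-6-en-3-yl]dodec-2-enamide, via benzotriazol-1-yl ester 32 (not isolated)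
Conditions: EDC·HCl, HOBt, i-Pr2NEt, DMF, 0 → 23 °C
Reagents that add atoms: none
Why: Carbodiimide-mediated amide coupling through the benzotriazolyl ester 32 acylates the primary amine much faster than the secondary or tertiary hydroxyls; the hindered amine base serves only to free the ammonium salt.

Step 18
Reactants: 33 (2E)-7-oxo-N-[(1R,2R,3S,5S,8R)-2,5,8-trihydroxy-9-oxobicyclo[3.3.1]non-6-en-3-yl]dodec-2-enamide
Product: 34 target
Conditions: VO(acac)2 (10 mol %), t-BuOOH (1.5 equiv, in decane), CH2Cl2, 0 → 23 °C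
Reagents that add atoms: tert-butyl hydroperoxide, CC(C)(C)OO
Why: Vanadium-catalysed hydroxyl-directed epoxidation with tert-butyl hydroperoxide: the C6 and C3 allylic hydroxyls both lie on the exo face of ring B, so oxygen should be delivered syn to them onto C7=C8 and set C7 and C8 as in the target, while the electron-poor enamide alkene has no directing hydroxyl and should not react.

**Compound list**

1 | (2S)-4-tert-butoxy-2-[(tert-butoxycarbonyl)amino]-4-oxobutanoic acid (N-Boc-L-aspartic acid 4-tert-butyl ester) | CC(C)(C)OC(=O)N[C@@H](CC(=O)OC(C)(C)C)C(=O)O | starting material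
2 | monobenzyl malonate | OC(=O)CC(=O)OCc1ccccc1 | starting material
3 | tert-butyl (3S)-3-[(tert-butoxycarbonyl)amino]-4-(imidazol-1-yl)-4-oxobutanoate (acyl imidazolide of 1, not isolated) | CC(C)(C)OC(=O)N[C@@H](CC(=O)OC(C)(C)C)C(=O)n1ccnc1 | intermediate
4 | 2-[(2S)-2-[(tert-butoxycarbonyl)amino]-4-tert-butoxy-4-oxobutanoyl]malonic acid monobenzyl ester (not isolated) | CC(C)(C)OC(=O)N[C@@H](CC(=O)OC(C)(C)C)C(=O)C(C(=O)O)C(=O)OCc1ccccc1 | intermediate
5 | 6-benzyl 1-tert-butyl (3S)-3-[(tert-butoxycarbonyl)amino]-4-oxohexanedioate | CC(C)(C)OC(=O)N[C@@H](CC(=O)OC(C)(C)C)C(=O)CC(=O)OCc1ccccc1 | intermediate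
6 | 6-benzyl 1-tert-butyl (3S,4R)-3-[(tert-butoxycarbonyl)amino]-4-hydroxyhexanedioate | CC(C)(C)OC(=O)N[C@@H](CC(=O)OC(C)(C)C)[C@H](O)CC(=O)OCc1ccccc1 | intermediate
7 | 6-benzyl 1-tert-butyl (3S,4R)-3-[(tert-butoxycarbonyl)amino]-4-[(tert-butyldimethylsilyl)oxy]hexanedioate | CC(C)(C)OC(=O)N[C@@H](CC(=O)OC(C)(C)C)[C@H](O[Si](C)(C)C(C)(C)C)CC(=O)OCc1ccccc1 | intermediate
8 | (3R,4S)-4-[(tert-butoxycarbonyl)amino]-6-tert-butoxy-3-[(tert-butyldimethylsilyl)oxy]-6-oxohexanoic acid | CC(C)(C)OC(=O)N[C@@H](CC(=O)OC(C)(C)C)[C@H](O[Si](C)(C)C(C)(C)C)CC(=O)O | intermediate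
9 | (4S)-4-benzyl-1,3-oxazolidin-2-one | O=C1N[C@@H](Cc2ccccc2)CO1 | starting material
10 | mixed anhydride of 8 with pivalic acid (not isolated) | CC(C)(C)OC(=O)N[C@@H](CC(=O)OC(C)(C)C)[C@H](O[Si](C)(C)C(C)(C)C)CC(=O)OC(=O)C(C)(C)C | intermediate
11 | (4S)-4-benzyl-3-[(3R,4S)-4-[(tert-butoxycarbonyl)amino]-6-tert-butoxy-3-[(tert-butyldimethylsilyl)oxy]-6-oxohexanoyl]-1,3-oxazolidin-2-one | CC(C)(C)OC(=O)N[C@@H](CC(=O)OC(C)(C)C)[C@H](O[Si](C)(C)C(C)(C)C)CC(=O)N1[C@@H](Cc2ccccc2)COC1=O | intermediate
12 | acrolein | C=CC=O | starting material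
13 | Z-dibutylboron enolate of 11 (not isolated) | CC(C)(C)OC(=O)N[C@@H](CC(=O)OC(C)(C)C)[C@H](O[Si](C)(C)C(C)(C)C)/C=C(\OB(CCCC)CCCC)N1[C@@H](Cc2ccccc2)COC1=O | intermediate
14 | O-dibutylboryl aldolate of 15 (not isolated) | CC(C)(C)OC(=O)N[C@@H](CC(=O)OC(C)(C)C)[C@H](O[Si](C)(C)C(C)(C)C)[C@H](C(=O)N1[C@@H](Cc2ccccc2)COC1=O)[C@H](OB(CCCC)CCCC)C=C | intermediate
15 | (4S)-4-benzyl-3-[(2R,3R,4S)-4-[(tert-butoxycarbonyl)amino]-6-tert-butoxy-3-[(tert-butyldimethylsilyl)oxy]-2-[(1R)-1-hydroxyprop-2-en-1-yl]-6-oxohexanoyl]-1,3-oxazolidin-2-one | CC(C)(C)OC(=O)N[C@@H](CC(=O)OC(C)(C)C)[C@H](O[Si](C)(C)C(C)(C)C)[C@H](C(=O)N1[C@@H](Cc2ccccc2)COC1=O)[C@H](O)C=C | intermediate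
16 | (4S)-4-benzyl-3-[(2R,3R,4S)-4-[(tert-butoxycarbonyl)amino]-6-tert-butoxy-3-[(tert-butyldimethylsilyl)oxy]-2-[(1R)-1-[(tert-butyldimethylsilyl)oxy]prop-2-en-1-yl]-6-oxohexanoyl]-1,3-oxazolidin-2-one | CC(C)(C)OC(=O)N[C@@H](CC(=O)OC(C)(C)C)[C@H](O[Si](C)(C)C(C)(C)C)[C@H](C(=O)N1[C@@H](Cc2ccccc2)COC1=O)[C@H](O[Si](C)(C)C(C)(C)C)C=C | intermediate
17 | tert-butyl (3S,4R,5R,6R)-3-[(tert-butoxycarbonyl)amino]-4,6-bis[(tert-butyldimethylsilyl)oxy]-5-(hydroxymethyl)oct-7-enoate | CC(C)(C)OC(=O)N[C@@H](CC(=O)OC(C)(C)C)[C@H](O[Si](C)(C)C(C)(C)C)[C@H](CO)[C@H](O[Si](C)(C)C(C)(C)C)C=C | intermediate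
18 | tert-butyl N-[(3S,4R,5R,6R)-4,6-bis[(tert-butyldimethylsilyl)oxy]-5-(hydroxymethyl)-1-oxooct-7-en-3-yl]carbamate | CC(C)(C)OC(=O)N[C@@H](CC=O)[C@H](O[Si](C)(C)C(C)(C)C)[C@H](CO)[C@H](O[Si](C)(C)C(C)(C)C)C=C | intermediate
19 | vinylmagnesium bromide | C=C[Mg]Br | starting material
20 | tert-butyl N-[(5S,6R,7R,8R)-6,8-bis[(tert-butyldimethylsilyl)oxy]-3-hydroxy-7-(hydroxymethyl)deca-1,9-dien-5-yl]carbamate (both C3 epimers) | CC(C)(C)OC(=O)N[C@@H](CC(O)C=C)[C@H](O[Si](C)(C)C(C)(C)C)[C@H](CO)[C@H](O[Si](C)(C)C(C)(C)C)C=C | intermediate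
21 | tert-butyl N-[(1S,2R,3R,4R,5Z)-2,4-bis[(tert-butyldimethylsilyl)oxy]-7-hydroxy-3-(hydroxymethyl)cyclooct-5-en-1-yl]carbamate (both C7 epimers) | CC(C)(C)OC(=O)N[C@H]1CC(O)/C=C\[C@@H](O[Si](C)(C)C(C)(C)C)[C@@H](CO)[C@H]1O[Si](C)(C)C(C)(C)C | intermediate
22 | tert-butyl N-[(1S,2R,3R,4R,5Z)-2,4-bis[(tert-butyldimethylsilyl)oxy]-3-formyl-7-oxocyclooct-5-en-1-yl]carbamate (formyl cis to both silyloxy groups and to NHBoc) | CC(C)(C)OC(=O)N[C@H]1CC(=O)/C=C\[C@@H](O[Si](C)(C)C(C)(C)C)[C@@H](C=O)[C@H]1O[Si](C)(C)C(C)(C)C | intermediate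
23 | Breslow intermediate: enaminol of 22 at C4 with the 2-(pentafluorophenyl)pyrrolotriazolylidene (not isolated) | CC(C)(C)OC(=O)N[C@H]1CC(=O)/C=C\[C@@H](O[Si](C)(C)C(C)(C)C)[C@@H](C(O)=C2N(c3c(F)c(F)c(F)c(F)c3F)N=C3CCCN23)[C@H]1O[Si](C)(C)C(C)(C)C | intermediate
24 | tert-butyl N-[(1R,2R,3S,5S,8R)-2,8-bis[(tert-butyldimethylsilyl)oxy]-5-hydroxy-9-oxobicyclo[3.3.1]non-6-en-3-yl]carbamate | CC(C)(C)OC(=O)N[C@H]1C[C@@]2(O)C(=O)[C@H]([C@H](O[Si](C)(C)C(C)(C)C)C=C2)[C@H]1O[Si](C)(C)C(C)(C)C | intermediate
25 | (1S,4R,5R,6R,7S)-7-amino-1,4,6-trihydroxybicyclo[3.3.1]non-2-en-9-one hydrochloride | Cl.N[C@H]1C[C@@]2(O)C(=O)[C@H]([C@H](O)C=C2)[C@H]1O | intermediate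
26 | hex-5-enenitrile | C=CCCCC#N | starting material
27 | pentylmagnesium bromide | CCCCC[Mg]Br | starting material
28 | N-bromomagnesio ketimine of undec-1-en-6-one (not isolated) | C=CCCCC(CCCCC)=N[Mg]Br | intermediate
29 | undec-1-en-6-one | C=CCCCC(=O)CCCCC | intermediate
30 | acrylic acid | C=CC(=O)O | starting material
31 | (2E)-7-oxododec-2-enoic acid | CCCCCC(=O)CCC/C=C/C(=O)O | intermediate
32 | benzotriazol-1-yl (2E)-7-oxododec-2-enoate (not isolated) | CCCCCC(=O)CCC/C=C/C(=O)On1nnc2ccccc12 | intermediate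
33 | (2E)-7-oxo-N-[(1R,2R,3S,5S,8R)-2,5,8-trihydroxy-9-oxobicyclo[3.3.1]non-6-en-3-yl]dodec-2-enamide | CCCCCC(=O)CCC/C=C/C(=O)N[C@H]1C[C@@]2(O)C(=O)[C@H]([C@H](O)C=C2)[C@H]1O | intermediate
34 | target | CCCCCC(=O)CCC/C=C/C(=O)N[C@H]1C[C@@]2(O)C(=O)[C@H]([C@H](O)[C@@H]3O[C@@H]32)[C@H]1O | target

**Count and risks**

Total steps: 18. Longest linear sequence: 16 (steps 1–14, 17 and 18, from 1); steps 15 and 16 make the side-chain acid.

Steps most likely to fail:

1. Step 13 (transannular benzoin). The carbene may add too slowly to the hindered, α-branched aldehyde, so that base-induced epimerisation or β-elimination at C5, or aldol closure from the C2 enolate, overtakes the C3–C4 bond formation; the ring may also not reach the conformation that brings C4 over C3. Fallback, from 22 back to 24: reductive instead of umpolung closure of the same bond. SmI2 (samarium diiodide, 2.5 equiv, THF, −78 °C) should effect the ketone–aldehyde pinacol coupling, which is known chemistry for ring closure, and give tert-butyl N-[2,8-bis[(tert-butyldimethylsilyl)oxy]-5,9-dihydroxybicyclo[3.3.1]non-6-en-3-yl]carbamate F1 (configuration at the C4 carbinol immaterial; conjugate coupling at C7 is excluded because it would need a four-membered ring). Parikh–Doering oxidation (SO3·pyridine, DMSO, i-Pr2NEt, 0 °C) of the secondary C4 hydroxyl beside the tertiary one then returns to ketol 24.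

2. Step 11 (eight-membered ring-closing metathesis). Intermolecular metathesis may outrun the entropically and transannularly disfavoured closure, or a ruthenium hydride may isomerise the allylic alcohol to the ethyl ketone. Fallback, from 20 back to 22: the order of oxidation and ring closure is reversed, so that the ring closes on a vinyl ketone. Dess–Martin oxidation of both hydroxyls of 20 gives tert-butyl N-[(5S,6R,7R,8R)-6,8-bis[(tert-butyldimethylsilyl)oxy]-7-formyl-3-oxodeca-1,9-dien-5-yl]carbamate F2. Its metathesis (second-generation Hoveyda–Grubbs catalyst, toluene, 80 °C, 1 mM) then closes the ring at the enone stage, where the sp2 C3 changes the conformational bias of the chain and the isomerisation path of the allylic alcohol no longer exists, and delivers 22 directly.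

3. Step 6 (auxiliary-controlled aldol). Enolisation of the hindered imide may be incomplete, the enolate may expel the β-silyloxy group, or the C9 centre may oppose the auxiliary and erode facial selectivity. Fallback, from 8 back to 17: stereocontrol is moved from the open, dipole-controlled boron transition state to a titanium-chelated one on a thiazolidinethione. Acid 8 is coupled with (4R)-4-benzyl-1,3-thiazolidine-2-thione (EDC·HCl, DMAP) to the N-acyl thiazolidinethione F3. Soft enolisation with TiCl4 (1 equiv) and i-Pr2NEt (1 equiv) at −78 °C and addition of acrolein should give, through the closed transition state in which the thiocarbonyl sulfur stays on titanium, the syn aldol F4 with the same C5 and C6 configuration as 15. Silylation (TBSOTf, 2,6-lutidine) gives the bis-silyl ether F5, and NaBH4 in THF/EtOH cleaves the auxiliary to alcohol 17.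

**Further compounds**

F1 | step 13 | tert-butyl N-[2,8-bis[(tert-butyldimethylsilyl)oxy]-5,9-dihydroxybicyclo[3.3.1]non-6-en-3-yl]carbamate (pinacol diol, C9-carbinol configuration open) | CC(C)(C)OC(=O)N[C@H]1C[C@@]2(O)C(O)[C@H]([C@H](O[Si](C)(C)C(C)(C)C)C=C2)[C@H]1O[Si](C)(C)C(C)(C)C
F2 | step 11 | tert-butyl N-[(5S,6R,7R,8R)-6,8-bis[(tert-butyldimethylsilyl)oxy]-7-formyl-3-oxodeca-1,9-dien-5-yl]carbamate | CC(C)(C)OC(=O)N[C@@H](CC(=O)C=C)[C@H](O[Si](C)(C)C(C)(C)C)[C@H](C=O)[C@H](O[Si](C)(C)C(C)(C)C)C=C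
F3 | step 6 | tert-butyl (3S,4R)-6-[(4R)-4-benzyl-2-thioxo-1,3-thiazolidin-3-yl]-3-[(tert-butoxycarbonyl)amino]-4-[(tert-butyldimethylsilyl)oxy]-6-oxohexanoate | CC(C)(C)OC(=O)N[C@@H](CC(=O)OC(C)(C)C)[C@H](O[Si](C)(C)C(C)(C)C)CC(=O)N1[C@H](Cc2ccccc2)CSC1=S
F4 | step 6 | syn aldol of F3 with acrolein, same chain configuration as 15 | CC(C)(C)OC(=O)N[C@@H](CC(=O)OC(C)(C)C)[C@H](O[Si](C)(C)C(C)(C)C)[C@H](C(=O)N1[C@H](Cc2ccccc2)CSC1=S)[C@H](O)C=C
F5 | step 6 | tert-butyldimethylsilyl ether of F4 | CC(C)(C)OC(=O)N[C@@H](CC(=O)OC(C)(C)C)[C@H](O[Si](C)(C)C(C)(C)C)[C@H](C(=O)N1[C@H](Cc2ccccc2)CSC1=S)[C@H](O[Si](C)(C)C(C)(C)C)C=C
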